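**Plan**
1. Numbering: C1 quaternary carbinol, C2 CH–OBz, C3 CH–OH, C4=C5 alkene, C6 ketone, C7 CH2OBz. O1, O2, O3, O6 and O7 are the oxygens on these carbons.
2. Retrosynthetic cuts, in order: the silyl caps; C6=O (back to a C5=C6 alkene and a C4 methylene); the O7–benzoyl bond; the C2–O2 bond (back to a C2–C3 oxirane opened from behind by the C7 benzoate); both oxirane C–O bonds at once; then O7–benzoyl, C1–O1 and the two added ring hydrogens, which leads to benzoic acid.
3. Enabling feature: without O2, O3 and O6 the six-membered carbocycle is a 1-substituted cyclohexa-2,5-dien-1-ol with a mirror plane through C1, C4 and C7. C2=C3 and C5=C6 are then mirror images of each other, and C1 becomes stereogenic as soon as one of them reacts.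
4. Forward order: the carbocycle is the ring of benzoic acid and is never built. The oxirane is the only ring made (step 6). A transient 1,3-dioxan-2-ylium ring (step 7) carries the benzoate from O7 to C2.
5. Stereochemistry: C1, C2 and C3 all come from one ligand-controlled, hydroxyl-directed epoxidation. C2 is then inverted once, stereospecifically, and the C6 centre of the ene step is erased.

Key step: step 6

Assumption: the sense of induction on this cyclic dienol cannot be derived with certainty from acyclic models. Both ligand antipodes are equally available, and whichever delivers the drawn enantiomer in a trial run is used.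

Step 1
Reactants: 1 benzoic acid
Product: 2 cyclohexa-2,5-diene-1-carboxylic acid
Conditions: Na, NH3(l), EtOH, −78 to −33 °C; NH4Cl; aq HCl, 0 °C
Reagents that add atoms: none
Why: In this Birch reduction the carboxylate steers protonation to the ipso and para carbons, so the unconjugated 1,4-dihydro acid should result and no stereocentre is formed.

Step 2
Reactants: 2 cyclohexa-2,5-diene-1-carboxylic acid
Product: 3 methyl cyclohexa-2,5-diene-1-carboxylate
Conditions: MeOH, H2SO4 (cat.), reflux
Reagents that add atoms: methanol, CO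
Why: Fischer esterification is safe at this stage because C1 carries no leaving group yet, so the skipped diene has no easy path to the arene.

Step 3
Reactants: 3 methyl cyclohexa-2,5-diene-1-carboxylate
Product: 5 methyl 1-hydroxycyclohexa-2,5-diene-1-carboxylate, via potassium dienolate 4 (not isolated)
Conditions: KHMDS, THF, −78 °C; 2-(phenylsulfonyl)-3-phenyloxaziridine, −78 °C; aq NH4Cl
Reagents that add atoms: 2-(phenylsulfonyl)-3-phenyloxaziridine, O=S(=O)(N1OC1c1ccccc1)c1ccccc1
Why: In this Davis oxidation (N-sulfonyloxaziridine hydroxylation of an ester enolate) the cross-conjugated dienolate should react at C1, as it does in Birch alkylations, and the ester keeps the achiral tertiary bis-allylic alcohol from ionising.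

Step 4
Reactants: 5 methyl 1-hydroxycyclohexa-2,5-diene-1-carboxylate
Product: 6 1-(hydroxymethyl)cyclohexa-2,5-dien-1-ol
Conditions: LiAlH4, Et2O, 0 °C; H2O, 15% aq NaOH, H2O work-up
Reagents that add atoms: none
Why: Hydride reduction of the ester leaves isolated alkenes untouched, and the basic work-up protects the acid-labile dienol from dehydration.

Step 5
Reactants: 6 1-(hydroxymethyl)cyclohexa-2,5-dien-1-ol; 7 benzoyl chloride
Product: 8 (1-hydroxycyclohexa-2,5-dien-1-yl)methyl benzoate
Conditions: 7 (1.05 equiv), Et3N, DMAP (cat.), CH2Cl2, −20 °C; Et3N-deactivated silica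
Reagents that add atoms: benzoyl chloride (7), O=C(Cl)c1ccccc1
Why: DMAP-catalysed acylation is chemoselective for the primary hydroxyl over the tertiary one, and the excess amine keeps the medium basic throughout.

Step 6
Reactants: 8 (1-hydroxycyclohexa-2,5-dien-1-yl)methyl benzoate; 9 cumene hydroperoxide
Product: 10 [(1R,2R,3R)-2,3-epoxy-1-hydroxycyclohex-5-en-1-yl]methyl benzoate (oxirane syn to O1 and anti to C7)
Conditions: Hf(OtBu)4 (10 mol %), trans-N,N'-dihydroxy-N,N'-bis(diphenylacetyl)cyclohexane-1,2-diamine (12 mol %, in the antipode that leads to (1R,2R,3R)-10), 9 (1.1 equiv), MgO, 4 Å MS, toluene, 0 °C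
Reagents that add atoms: cumene hydroperoxide (9), CC(C)(OO)c1ccccc1
Why: Ligand exchange puts the C1 alkoxide of 8 and an η2-bound cumyl peroxide on the same Hf(IV) centre held by the C2-symmetric bishydroxamate, and the distal peroxide oxygen passes to the neighbouring alkene in a concerted spiro-type transfer; the reaction type is the metal–bishydroxamic acid epoxidation of tertiary allylic alcohols, as also used to desymmetrise bis-allylic carbinols. The oxirane, the only ring closed, forms by suprafacial [2+1] addition of that oxygen to C2=C3 with both C–O bonds made in one event, so the cis ring alkene fixes C2 and C3 relative to each other. The C1–O–Hf tether confines delivery to the hydroxyl-bearing face, which places O on C2 and C3 syn to O1 and anti to the C7 arm. The chiral pocket decides which of the two mirror-image alkenes lies under the peroxide, and this single choice turns prochiral C1 into the (R)-centre and gives (1R,2R,3R)-10. The step needs enantiotopic-group selectivity (ligand), syn facial selectivity (alkoxide binding, with O7 acylated and therefore not competing) and mono-oxidation (about one equivalent of oxidant); a second epoxidation should consume the mismatched minor enantiomer faster and ends in an achiral meso bis-epoxide, which can only raise the enantiomeric purity of 10. The alkoxide medium with MgO and sieves holds back loss of water from the dienol to the arene.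

Step 7
Reactants: 10 [(1R,2R,3R)-2,3-epoxy-1-hydroxycyclohex-5-en-1-yl]methyl benzoate
Product: 12 (1R,2S,3R)-1-(hydroxymethyl)-1,3-bis(triethylsilyloxy)cyclohex-5-en-2-yl benzoate, via dioxanylium triflate 11 (not isolated)
Conditions: TESOTf (2.5 equiv), 2,6-di-tert-butyl-4-methylpyridine, CH2Cl2, −78 to −40 °C; then H2O–THF, 0 °C; aq NaHCO3 wash
Reagents that add atoms: triethylsilyl trifluoromethanesulfonate, CC[Si](CC)(CC)OS(=O)(=O)C(F)(F)F; water, O
Why: This is a Lewis-acid epoxide opening with anchimeric assistance by an ester (acyloxonium route): the silyl triflate caps O1 and activates the oxirane oxygen, the benzoate carbonyl on the opposite ring face attacks C2 from behind in a 6-exo, trans-diaxial (Fürst–Plattner) opening that inverts C2 to (S), the untouched C3–O bond emerges as its TES ether, and mildly acidic hydrolysis of 11 through the hemiorthoester should release the less hindered primary O7.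

Step 8
Reactants: 12 (1R,2S,3R)-1-(hydroxymethyl)-1,3-bis(triethylsilyloxy)cyclohex-5-en-2-yl benzoate; 7 benzoyl chloride
Product: 13 [(1R,2S,3R)-2-benzoyloxy-1,3-bis(triethylsilyloxy)cyclohex-5-en-1-yl]methyl benzoate
Conditions: 7 (1.5 equiv), pyridine, DMAP (cat.), CH2Cl2, 0 °C to rt
Reagents that add atoms: benzoyl chloride (7), O=C(Cl)c1ccccc1
Why: With O1 and O3 silylated, DMAP-catalysed acylation can reach only the O2/O7 pair, so any benzoyl shift back to O7 is harmless because that shift is reversible under amine base and drains through the faster-reacting primary alcohol (Curtin–Hammett) to the same dibenzoate.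

Step 9
Reactants: 13 [(1R,2S,3R)-2-benzoyloxy-1,3-bis(triethylsilyloxy)cyclohex-5-en-1-yl]methyl benzoate
Product: 16 [(1R,2S,3R)-2-benzoyloxy-6-oxo-1,3-bis(triethylsilyloxy)cyclohex-4-en-1-yl]methyl benzoate, via allylic hydroperoxide 14 (not isolated), via allylic peracetate 15 (not isolated)
Conditions: O2, tetrakis(pentafluorophenyl)porphyrin (cat.), white LED, CCl4, 0 °C; then Ac2O, pyridine, DMAP (cat.), 0 °C to rt
Reagents that add atoms: dioxygen, O=O
Why: In this Schenck ene reaction followed by Kornblum–DeLaMare-type dehydration, C1 carries no hydrogen, so hydrogen can be taken only from C4, oxygen can bind only at C6 and the alkene must shift to C4=C5; the transient C6 centre (expected on the face of the pseudoaxial C4–H, away from the C7 arm) disappears on loss of acetic acid, and the slow reaction of this electron-poor cis alkene is met with a solvent of long singlet-oxygen lifetime and a bleach-resistant sensitiser.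

Step 10
Reactants: 16 [(1R,2S,3R)-2-benzoyloxy-6-oxo-1,3-bis(triethylsilyloxy)cyclohex-4-en-1-yl]methyl benzoate
Product: 17 [(1R,2S,3R)-2-benzoyloxy-1,3-dihydroxy-6-oxocyclohex-4-en-1-yl]methyl benzoate (CNP0212960.1)
Conditions: HF·pyridine, pyridine, THF, 0 °C to rt
Reagents that add atoms: none
Why: Fluoride cleavage of both TES ethers in a weakly acidic buffer avoids the base that would cause O2-to-O3 benzoyl migration or vinylogous elimination, and no stereocentre is touched.

**Compound list**
1 | benzoic acid | OC(=O)c1ccccc1 | starting material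
2 | cyclohexa-2,5-diene-1-carboxylic acid | OC(=O)C1C=CCC=C1 | intermediate
3 | methyl cyclohexa-2,5-diene-1-carboxylate | COC(=O)C1C=CCC=C1 | intermediate
4 | potassium dienolate of 3 (not isolated) | COC([O-])=C1C=CCC=C1.[K+] | intermediate
5 | methyl 1-hydroxycyclohexa-2,5-diene-1-carboxylate | COC(=O)C1(O)C=CCC=C1 | intermediate
6 | 1-(hydroxymethyl)cyclohexa-2,5-dien-1-ol | OCC1(O)C=CCC=C1 | intermediate
7 | benzoyl chloride | O=C(Cl)c1ccccc1 | starting material
8 | (1-hydroxycyclohexa-2,5-dien-1-yl)methyl benzoate | OC1(COC(=O)c2ccccc2)C=CCC=C1 | intermediate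
9 | cumene hydroperoxide | CC(C)(OO)c1ccccc1 | starting material
10 | [(1R,2R,3R)-2,3-epoxy-1-hydroxycyclohex-5-en-1-yl]methyl benzoate, oxirane syn to O1 | O=C(OC[C@]1(O)C=CC[C@H]2O[C@H]21)c1ccccc1 | intermediate
11 | 2-phenyl-1,3-dioxan-2-ylium triflate spanning O7 and O2, cis-fused at C1–C2, O1 and O3 as TES ethers (not isolated) | c1ccccc1C2=[O+][C@H]3[C@H](O[Si](CC)(CC)CC)CC=C[C@@]3(O[Si](CC)(CC)CC)CO2.[O-]S(=O)(=O)C(F)(F)F | intermediate
12 | (1R,2S,3R)-1-(hydroxymethyl)-1,3-bis(triethylsilyloxy)cyclohex-5-en-2-yl benzoate | OC[C@]1(O[Si](CC)(CC)CC)C=CC[C@@H](O[Si](CC)(CC)CC)[C@@H]1OC(=O)c1ccccc1 | intermediate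
13 | [(1R,2S,3R)-2-benzoyloxy-1,3-bis(triethylsilyloxy)cyclohex-5-en-1-yl]methyl benzoate | O=C(OC[C@]1(O[Si](CC)(CC)CC)C=CC[C@@H](O[Si](CC)(CC)CC)[C@@H]1OC(=O)c1ccccc1)c1ccccc1 | intermediate
14 | [(1R,2S,3R,6S)-2-benzoyloxy-6-hydroperoxy-1,3-bis(triethylsilyloxy)cyclohex-4-en-1-yl]methyl benzoate (not isolated; C6 as expected, of no consequence) | O=C(OC[C@]1(O[Si](CC)(CC)CC)[C@@H](OO)C=C[C@@H](O[Si](CC)(CC)CC)[C@@H]1OC(=O)c1ccccc1)c1ccccc1 | intermediate
15 | O-acetyl derivative (peracetate) of 14 (not isolated) | O=C(OC[C@]1(O[Si](CC)(CC)CC)[C@@H](OOC(C)=O)C=C[C@@H](O[Si](CC)(CC)CC)[C@@H]1OC(=O)c1ccccc1)c1ccccc1 | intermediate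
16 | [(1R,2S,3R)-2-benzoyloxy-6-oxo-1,3-bis(triethylsilyloxy)cyclohex-4-en-1-yl]methyl benzoate | O=C(OC[C@]1(O[Si](CC)(CC)CC)C(=O)C=C[C@@H](O[Si](CC)(CC)CC)[C@@H]1OC(=O)c1ccccc1)c1ccccc1 | intermediate
17 | [(1R,2S,3R)-2-benzoyloxy-1,3-dihydroxy-6-oxocyclohex-4-en-1-yl]methyl benzoate | O=C(OC[C@]1(O)C(=O)C=C[C@@H](O)[C@@H]1OC(=O)c1ccccc1)c1ccccc1 | target

**Total step count:** 10. **Longest linear sequence:** 10 steps from benzoic acid.

**Steps most likely to fail**

1. **Step 6.**
   - Risks: metal-induced loss of water with aromatisation of the dienol, weak discrimination between the two enantiotopic alkenes of a flat and nearly symmetric ring, and over-oxidation.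
   - Fallback: a covalent resolving group with substrate-directed epoxidation replaces catalyst control. It sets out from 6 and returns at 10.
   - Route: diol 6 is acylated at the primary hydroxyl with (1S)-camphanic chloride (Et3N, DMAP, CH2Cl2, −20 °C) to give the dienol camphanate F1. Buffered mCPBA (Na2HPO4, CH2Cl2, 0 °C) epoxidises one alkene on the hydroxyl face; Henbest direction is reinforced here by the bulk of the C7 arm. This gives the (1R,2R,3R)-epoxy camphanate F2 and the (1S,2S,3S)-epoxy camphanate F3, which are separated by crystallisation or chromatography. Methanolysis of F2 (K2CO3, MeOH, 0 °C) gives the epoxy diol F4, and primary-selective benzoylation with 7 as in step 5 gives 10.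

2. **Step 9.**
   - Risks: a very slow ene reaction at an electron-poor 1,2-disubstituted alkene, bleaching of the sensitiser during long irradiation, and base-induced elimination during the dehydration.
   - Fallback: epoxide-to-allylic-alcohol transposition replaces C–H oxygenation. It sets out from 13 and returns at 16.
   - Route: buffered mCPBA converts 13 into the 5,6-epoxide F5. It is drawn for attack away from the C7 arm, but the other face serves equally because C5 and C6 lose their configuration later. Phenylselenide (PhSeSePh, NaBH4, EtOH) opens the epoxide trans-diaxially at C5, the carbon remote from the quaternary centre, to give the hydroxy selenide F6. H2O2 with pyridine gives the selenoxide F7, which eliminates syn towards C4 and away from the carbinol carbon to give the allylic alcohol F8. Dess–Martin oxidation then gives 16.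

3. **Step 7.**
   - Risks: elimination towards C4 or a hydride shift of the activated oxirane competing with participation, and silyl or acyl scrambling during hydrolysis.
   - Fallback: a carbonate serves as the internal nucleophile, so that a neutral cyclic product forms irreversibly and no hemiorthoester has to choose a direction. It sets out from 10 and returns at 13.
   - Route: methanolysis of 10 (K2CO3, MeOH, 0 °C) gives the epoxy diol F4. Boc2O (Et3N, cat. DMAP) carbonates the primary hydroxyl to give the tert-butyl carbonate F9. BF3·OEt2 (CH2Cl2, −40 °C) triggers backside 6-exo attack at C2 with loss of the tert-butyl group to give the six-membered cyclic carbonate F10, with O1–H and O3–H free. TESOTf with 2,6-lutidine gives the bis-silyl ether F11, methanolysis of the carbonate gives the 2,7-diol F12, and double benzoylation with 7 (pyridine, DMAP) gives 13.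

**Further compounds**
F1 | step 6 | (1-hydroxycyclohexa-2,5-dien-1-yl)methyl (1S,4R)-camphanate | CC1(C)[C@@]2(C)CC[C@@]1(OC2=O)C(=O)OCC1(O)C=CCC=C1
F2 | step 6 | [(1R,2R,3R)-2,3-epoxy-1-hydroxycyclohex-5-en-1-yl]methyl (1S,4R)-camphanate | CC1(C)[C@@]2(C)CC[C@@]1(OC2=O)C(=O)OC[C@]1(O)C=CC[C@H]2O[C@H]21
F3 | step 6 | [(1S,2S,3S)-2,3-epoxy-1-hydroxycyclohex-5-en-1-yl]methyl (1S,4R)-camphanate | CC1(C)[C@@]2(C)CC[C@@]1(OC2=O)C(=O)OC[C@@]1(O)C=CC[C@@H]2O[C@@H]21
F4 | step 6 | (1R,2R,3R)-2,3-epoxy-1-(hydroxymethyl)cyclohex-5-en-1-ol | OC[C@]1(O)C=CC[C@H]2O[C@H]21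
F5 | step 9 | 5,6-epoxide of 13 (oxirane anti to C7) | O=C(OC[C@]1(O[Si](CC)(CC)CC)[C@H]2O[C@H]2C[C@@H](O[Si](CC)(CC)CC)[C@@H]1OC(=O)c1ccccc1)c1ccccc1
F6 | step 9 | 6-hydroxy-5-(phenylselanyl) derivative from F5 | O=C(OC[C@]1(O[Si](CC)(CC)CC)[C@@H](O)[C@H]([Se]c2ccccc2)C[C@@H](O[Si](CC)(CC)CC)[C@@H]1OC(=O)c1ccccc1)c1ccccc1
F7 | step 9 | selenoxide of F6 | O=C(OC[C@]1(O[Si](CC)(CC)CC)[C@@H](O)[C@H]([Se](=O)c2ccccc2)C[C@@H](O[Si](CC)(CC)CC)[C@@H]1OC(=O)c1ccccc1)c1ccccc1
F8 | step 9 | [(1S,2S,3R)-2-benzoyloxy-6-hydroxy-1,3-bis(triethylsilyloxy)cyclohex-4-en-1-yl]methyl benzoate | O=C(OC[C@]1(O[Si](CC)(CC)CC)[C@@H](O)C=C[C@@H](O[Si](CC)(CC)CC)[C@@H]1OC(=O)c1ccccc1)c1ccccc1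
F9 | step 7 | tert-butyl [(1R,2R,3R)-2,3-epoxy-1-hydroxycyclohex-5-en-1-yl]methyl carbonate | CC(C)(C)OC(=O)OC[C@]1(O)C=CC[C@H]2O[C@H]21
F10 | step 7 | cyclic O2,O7-carbonate of the (1R,2S,3R)-tetraol, O1–H and O3–H free | O=C1OC[C@]2(O)C=CC[C@@H](O)[C@@H]2O1
F11 | step 7 | O1,O3-bis(triethylsilyl) ether of F10 | O=C1OC[C@]2(O[Si](CC)(CC)CC)C=CC[C@@H](O[Si](CC)(CC)CC)[C@@H]2O1
F12 | step 7 | (1R,2S,3R)-1-(hydroxymethyl)-1,3-bis(triethylsilyloxy)cyclohex-5-en-2-ol | OC[C@]1(O[Si](CC)(CC)CC)C=CC[C@@H](O[Si](CC)(CC)CC)[C@@H]1O
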